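## Retrosynthetic overview

1. The chalcone C=C is made last by Claisen–Schmidt condensation on an aryl methyl ketone; the acetyl group comes from a Hoesch acylation of the symmetric 2,6-dihydroxy-4-methoxyphenyl ring.
2. The C2–aryl bond comes from a nickel/photoredox decarboxylative arylation of an oxane-2-carboxylic acid (axial capture of the C2 radical, aryl trans to the C4 and C6 groups); the C4–aryl bond comes from a diastereoconvergent Negishi coupling of an oxan-4-ylzinc reagent (aryl equatorial).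
3. The oxane is the only ring formed (all four benzene rings are bought): a bromo-Prins cyclization of an (S)-homoallylic alcohol with ethyl glyoxylate closes C2–C3 and leaves an ester on C2 and a bromide on C4 as the two exchangeable handles.
4. Feature that makes this possible: in the oxane ring (O1, C2–C6), C2 is bonded to the ring oxygen O1, and O1–C6–C5–C4=C3 is a homoallylic alcohol. An aldehyde carbon on O1 becomes the oxocarbenium carbon C2, the alkene terminus C3 reaches it through a six-membered chair, and the positive charge lands on C4, the carbon that must later carry an aryl ring.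
5. The C6 stereocentre comes from a Brown allylboration and controls C4 (thermodynamic) and C2 (kinetic) in turn.

Key step: step 2

Remark: oxane numbering is O1, C2 (4-hydroxyphenyl), C3, C4 (acylated dihydroxy-methoxyphenyl ring), C5, C6 (arylethyl). The target is (2R,4R,6S): the C2 aryl is trans to the cis-related C4 and C6 groups, which is the less stable C2 epimer. C2 is therefore set last under kinetic control, and no strong acid (only a cold acetic acid quench) is used after that point.

## Route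

Step 1
Reactants: 1 3-[4-(benzyloxy)phenyl]propanal
Product: 3 (3S)-1-[4-(benzyloxy)phenyl]hex-5-en-3-ol, via borinate ester 2 (not isolated)
Conditions: (+)-Ipc2B(allyl) [from (−)-α-pinene], Et2O, −78 °C; then NaOH, H2O2, 0 °C to 25 °C
Reagents that add atoms: (+)-B-allyldiisopinocampheylborane, C=CCB([C@H]1C[C@H]2C[C@@H]([C@@H]1C)C2(C)C)[C@H]1C[C@H]2C[C@@H]([C@@H]1C)C2(C)C
Why: Brown allylboration through a closed chair transition state; the isopinocampheyl groups from (−)-α-pinene should direct allyl transfer to the aldehyde face that gives the (S)-carbinol (C6 of the target), as with other unbranched aliphatic aldehydes.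

Step 2
Reactants: 3 (3S)-1-[4-(benzyloxy)phenyl]hex-5-en-3-ol; 4 ethyl glyoxylate
Product: 6 ethyl (2S,4R,6S)-6-{2-[4-(benzyloxy)phenyl]ethyl}-4-bromooxane-2-carboxylate, via oxocarbenium ion 5 (not isolated)
Conditions: TMSBr (1.5 equiv), InBr3 (10 mol %), CH2Cl2, 0 °C
Reagents that add atoms: bromotrimethylsilane, C[Si](C)(C)Br
Why: Prins cyclization: alcohol 3 and ethyl glyoxylate form a hemiacetal that TMSBr/InBr3 ionizes to the (E)-oxocarbenium ion 5, the alkene terminus C3 attacks C2, and the secondary C4 cation is captured by bromide. The closest known reaction type is the Lewis acid-mediated halo-Prins cyclization of homoallylic alcohols with aldehydes (glyoxylates included) to 4-halooxanes. The oxane closes in a 6-endo mode through a chair transition state. The new C2 centre (ester equatorial, cis to the C6 side chain) is controlled by the C6 stereocentre through the (E)-oxocarbenium chair, and the C4 centre (bromide equatorial) by equatorial capture of the cation; both are provisional, since C4 is later equilibrated through the organozinc and C2 passes through a radical. The step needs cyclization to outrun 2-oxonia-Cope side-chain exchange and loss of configuration at C6, which the lack of a cation-stabilising group on C6, the bromide-rich medium and 0 °C should secure, and it needs the benzyl ether to survive, which the short reaction at 0 °C should allow.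

Step 3
Reactants: 7 5-methoxybenzene-1,3-diol
Product: 8 1-methoxy-3,5-bis(methoxymethoxy)benzene
Conditions: NaH, MOMCl, DMF, 0 °C to 25 °C
Reagents that add atoms: chloromethyl methyl ether, COCCl
Why: Williamson-type O-alkylation of both phenoxides; the MOM ethers serve as directing groups for the lithiation that follows.

Step 4
Reactants: 8 1-methoxy-3,5-bis(methoxymethoxy)benzene
Product: 10 2-iodo-5-methoxy-1,3-bis(methoxymethoxy)benzene, via aryllithium 9 (not isolated)
Conditions: n-BuLi, THF, 0 °C; then I2, −78 °C to 25 °C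
Reagents that add atoms: iodine, II
Why: Directed ortho-metalation: the position flanked by the two MOM ethers is doubly chelated and most acidic, so lithiation and iodine quench should place iodine para to the methoxy group, which fixes the regiochemistry of the later C4–aryl bond.

Step 5
Reactants: 6 ethyl (2S,4R,6S)-6-{2-[4-(benzyloxy)phenyl]ethyl}-4-bromooxane-2-carboxylate; 10 2-iodo-5-methoxy-1,3-bis(methoxymethoxy)benzene
Product: 12 ethyl (2S,4R,6S)-6-{2-[4-(benzyloxy)phenyl]ethyl}-4-[4-methoxy-2,6-bis(methoxymethoxy)phenyl]oxane-2-carboxylate, via alkylzinc bromide 11 (not isolated)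
Conditions: Zn dust, LiCl, THF, 50 °C; then 10, Pd(OAc)2 (2 mol %), CPhos (4 mol %), THF, 25 °C
Reagents that add atoms: none
Why: Zinc insertion followed by Negishi coupling; substituted cycloalkylzinc reagents epimerize at the metal-bearing carbon and couple through the more stable equatorial palladium intermediate, so the aryl group should end equatorial at C4, cis to the C2 and C6 substituents, and CPhos is chosen to hold back β-hydride elimination with the doubly ortho-substituted aryl iodide.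

Step 6
Reactants: 12 ethyl (2S,4R,6S)-6-{2-[4-(benzyloxy)phenyl]ethyl}-4-[4-methoxy-2,6-bis(methoxymethoxy)phenyl]oxane-2-carboxylate
Product: 13 ethyl (2S,4R,6S)-6-{2-[4-(benzyloxy)phenyl]ethyl}-4-(2,6-dihydroxy-4-methoxyphenyl)oxane-2-carboxylate
Conditions: HCl (aq., cat.), EtOH, 50 °C
Reagents that add atoms: none
Why: Acid-catalysed acetal exchange removes both MOM groups; ethanol leaves the ethyl ester unchanged and the oxane has no ionizable benzylic C–O bond at this stage.

Step 7
Reactants: 13 ethyl (2S,4R,6S)-6-{2-[4-(benzyloxy)phenyl]ethyl}-4-(2,6-dihydroxy-4-methoxyphenyl)oxane-2-carboxylate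
Product: 15 ethyl (2S,4R,6S)-4-(3-acetyl-2,6-dihydroxy-4-methoxyphenyl)-6-{2-[4-(benzyloxy)phenyl]ethyl}oxane-2-carboxylate, via ketiminium chloride 14 (not isolated)
Conditions: MeCN, ZnCl2, HCl (g), Et2O, 0 °C; then H2O, 60 °C
Reagents that add atoms: acetonitrile, CC#N; water, O
Why: Hoesch reaction (nitrilium acylation of a phloroglucinol-type ring, then hydrolysis of the ketiminium salt); the two free ring positions are equivalent, each ortho to one hydroxyl and to the methoxy group, so only one regioisomer is possible, and the 4-(benzyloxy)phenyl ring is far less nucleophilic.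

Step 8
Reactants: 15 ethyl (2S,4R,6S)-4-(3-acetyl-2,6-dihydroxy-4-methoxyphenyl)-6-{2-[4-(benzyloxy)phenyl]ethyl}oxane-2-carboxylate
Product: 16 ethyl (2S,4R,6S)-4-[3-acetyl-2,6-bis(benzyloxy)-4-methoxyphenyl]-6-{2-[4-(benzyloxy)phenyl]ethyl}oxane-2-carboxylate
Conditions: BnBr, K2CO3, DMF, 60 °C
Reagents that add atoms: benzyl bromide, BrCc1ccccc1
Why: Williamson ether synthesis; both phenols are masked so that phenoxides do not quench the photoredox step, and the new benzyl ethers leave together with the others in step 11.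

Step 9
Reactants: 16 ethyl (2S,4R,6S)-4-[3-acetyl-2,6-bis(benzyloxy)-4-methoxyphenyl]-6-{2-[4-(benzyloxy)phenyl]ethyl}oxane-2-carboxylate
Product: 17 (2S,4R,6S)-4-[3-acetyl-2,6-bis(benzyloxy)-4-methoxyphenyl]-6-{2-[4-(benzyloxy)phenyl]ethyl}oxane-2-carboxylic acid
Conditions: LiOH, THF/H2O, 25 °C; then aq. HCl to pH 3
Reagents that add atoms: lithium hydroxide, [Li+].[OH-]
Why: Saponification of the activated α-alkoxy ester; any epimerization at C2 is irrelevant because C2 becomes a radical in the next step.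

Step 10
Reactants: 17 (2S,4R,6S)-4-[3-acetyl-2,6-bis(benzyloxy)-4-methoxyphenyl]-6-{2-[4-(benzyloxy)phenyl]ethyl}oxane-2-carboxylic acid; 18 1-(benzyloxy)-4-iodobenzene
Product: 19 1-{2,4-bis(benzyloxy)-3-[(2R,4R,6S)-2-[4-(benzyloxy)phenyl]-6-{2-[4-(benzyloxy)phenyl]ethyl}oxan-4-yl]-6-methoxyphenyl}ethan-1-one
Conditions: Ir[dF(CF3)ppy]2(dtbbpy)PF6 (1 mol %), NiCl2(dme) (10 mol %), dtbbpy, Cs2CO3, DMF, blue LEDs, 25 °C
Reagents that add atoms: none
Why: Nickel/photoredox decarboxylative arylation of a cyclic α-oxy acid; with the C4 and C6 groups equatorial, the C2 oxanyl radical should be captured by nickel along the axial direction (as in radical C-glycosylation), so the aryl group should enter trans to both and give the (2R) centre under kinetic, acid-free conditions.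

Step 11
Reactants: 19 1-{2,4-bis(benzyloxy)-3-[(2R,4R,6S)-2-[4-(benzyloxy)phenyl]-6-{2-[4-(benzyloxy)phenyl]ethyl}oxan-4-yl]-6-methoxyphenyl}ethan-1-one
Product: 20 1-{2,4-dihydroxy-3-[(2R,4R,6S)-2-(4-hydroxyphenyl)-6-[2-(4-hydroxyphenyl)ethyl]oxan-4-yl]-6-methoxyphenyl}ethan-1-one
Conditions: H2 (1 atm), Pd/C, EtOAc/EtOH, 25 °C
Reagents that add atoms: none
Why: Hydrogenolysis of the four aryl benzyl ethers, which should be much faster than cleavage of the secondary benzylic C2–O1 bond or reduction of the hindered aryl ketone; the neutral conditions leave the axial C2 aryl group in place.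

Step 12
Reactants: 20 1-{2,4-dihydroxy-3-[(2R,4R,6S)-2-(4-hydroxyphenyl)-6-[2-(4-hydroxyphenyl)ethyl]oxan-4-yl]-6-methoxyphenyl}ethan-1-one; 21 4-hydroxybenzaldehyde
Product: 23 (2E)-1-{2,4-dihydroxy-3-[(2R,4R,6S)-2-(4-hydroxyphenyl)-6-[2-(4-hydroxyphenyl)ethyl]oxan-4-yl]-6-methoxyphenyl}-3-(4-hydroxyphenyl)prop-2-en-1-one, via aldol adduct 22 (not isolated)
Conditions: KOH, EtOH/H2O, 25 °C; then AcOH to pH 6, 0 °C
Reagents that add atoms: none
Why: Claisen–Schmidt condensation: the methyl ketone enolate adds to the aldehyde and aldol 22 loses water by E1cB to the conjugated (E)-enone; no stereocentre is touched and the basic medium avoids acid-induced ring opening at C2.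

## Compound list

1 | 3-[4-(benzyloxy)phenyl]propanal | O=CCCc1ccc(OCc2ccccc2)cc1 | starting material
2 | (3S)-1-[4-(benzyloxy)phenyl]hex-5-en-3-yl diisopinocampheylborinate | C=CC[C@H](CCc1ccc(OCc2ccccc2)cc1)OB([C@H]1C[C@H]2C[C@@H]([C@@H]1C)C2(C)C)[C@H]1C[C@H]2C[C@@H]([C@@H]1C)C2(C)C | intermediate
3 | (3S)-1-[4-(benzyloxy)phenyl]hex-5-en-3-ol | C=CC[C@@H](O)CCc1ccc(OCc2ccccc2)cc1 | intermediate
4 | ethyl glyoxylate | CCOC(=O)C=O | starting material
5 | (E)-oxocarbenium bromide from 3 and 4 | C=CC[C@H](CCc1ccc(OCc2ccccc2)cc1)/[O+]=C/C(=O)OCC.[Br-] | intermediate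
6 | ethyl (2S,4R,6S)-6-{2-[4-(benzyloxy)phenyl]ethyl}-4-bromooxane-2-carboxylate | Br[C@@H]1C[C@H](CCc2ccc(OCc3ccccc3)cc2)O[C@H](C(=O)OCC)C1 | intermediate
7 | 5-methoxybenzene-1,3-diol | COc1cc(O)cc(O)c1 | starting material
8 | 1-methoxy-3,5-bis(methoxymethoxy)benzene | COCOc1cc(OC)cc(OCOC)c1 | intermediate
9 | [4-methoxy-2,6-bis(methoxymethoxy)phenyl]lithium | [Li]c1c(OCOC)cc(OC)cc1OCOC | intermediate
10 | 2-iodo-5-methoxy-1,3-bis(methoxymethoxy)benzene | COCOc1cc(OC)cc(OCOC)c1I | intermediate
11 | {(2S,6S)-2-(ethoxycarbonyl)-6-{2-[4-(benzyloxy)phenyl]ethyl}oxan-4-yl}zinc bromide (C4 epimers interconvert) | Br[Zn]C1C[C@H](CCc2ccc(OCc3ccccc3)cc2)O[C@H](C(=O)OCC)C1 | intermediate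
12 | ethyl (2S,4R,6S)-6-{2-[4-(benzyloxy)phenyl]ethyl}-4-[4-methoxy-2,6-bis(methoxymethoxy)phenyl]oxane-2-carboxylate | COCOc1cc(OC)cc(OCOC)c1[C@@H]1C[C@H](CCc2ccc(OCc3ccccc3)cc2)O[C@H](C(=O)OCC)C1 | intermediate
13 | ethyl (2S,4R,6S)-6-{2-[4-(benzyloxy)phenyl]ethyl}-4-(2,6-dihydroxy-4-methoxyphenyl)oxane-2-carboxylate | COc1cc(O)c([C@@H]2C[C@H](CCc3ccc(OCc4ccccc4)cc3)O[C@H](C(=O)OCC)C2)c(O)c1 | intermediate
14 | 1-{3-[(2S,4R,6S)-2-(ethoxycarbonyl)-6-{2-[4-(benzyloxy)phenyl]ethyl}oxan-4-yl]-2,4-dihydroxy-6-methoxyphenyl}ethan-1-iminium chloride | COc1cc(O)c([C@@H]2C[C@H](CCc3ccc(OCc4ccccc4)cc3)O[C@H](C(=O)OCC)C2)c(O)c1C(C)=[NH2+].[Cl-] | intermediate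
15 | ethyl (2S,4R,6S)-4-(3-acetyl-2,6-dihydroxy-4-methoxyphenyl)-6-{2-[4-(benzyloxy)phenyl]ethyl}oxane-2-carboxylate | COc1cc(O)c([C@@H]2C[C@H](CCc3ccc(OCc4ccccc4)cc3)O[C@H](C(=O)OCC)C2)c(O)c1C(C)=O | intermediate
16 | ethyl (2S,4R,6S)-4-[3-acetyl-2,6-bis(benzyloxy)-4-methoxyphenyl]-6-{2-[4-(benzyloxy)phenyl]ethyl}oxane-2-carboxylate | COc1cc(OCc2ccccc2)c([C@@H]2C[C@H](CCc3ccc(OCc4ccccc4)cc3)O[C@H](C(=O)OCC)C2)c(OCc2ccccc2)c1C(C)=O | intermediate
17 | (2S,4R,6S)-4-[3-acetyl-2,6-bis(benzyloxy)-4-methoxyphenyl]-6-{2-[4-(benzyloxy)phenyl]ethyl}oxane-2-carboxylic acid | COc1cc(OCc2ccccc2)c([C@@H]2C[C@H](CCc3ccc(OCc4ccccc4)cc3)O[C@H](C(=O)O)C2)c(OCc2ccccc2)c1C(C)=O | intermediate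
18 | 1-(benzyloxy)-4-iodobenzene | Ic1ccc(OCc2ccccc2)cc1 | starting material
19 | 1-{2,4-bis(benzyloxy)-3-[(2R,4R,6S)-2-[4-(benzyloxy)phenyl]-6-{2-[4-(benzyloxy)phenyl]ethyl}oxan-4-yl]-6-methoxyphenyl}ethan-1-one | COc1cc(OCc2ccccc2)c([C@@H]2C[C@H](CCc3ccc(OCc4ccccc4)cc3)O[C@@H](c3ccc(OCc4ccccc4)cc3)C2)c(OCc2ccccc2)c1C(C)=O | intermediate
20 | 1-{2,4-dihydroxy-3-[(2R,4R,6S)-2-(4-hydroxyphenyl)-6-[2-(4-hydroxyphenyl)ethyl]oxan-4-yl]-6-methoxyphenyl}ethan-1-one | COc1cc(O)c([C@@H]2C[C@H](CCc3ccc(O)cc3)O[C@@H](c3ccc(O)cc3)C2)c(O)c1C(C)=O | intermediate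
21 | 4-hydroxybenzaldehyde | O=Cc1ccc(O)cc1 | starting material
22 | 1-{2,4-dihydroxy-3-[(2R,4R,6S)-2-(4-hydroxyphenyl)-6-[2-(4-hydroxyphenyl)ethyl]oxan-4-yl]-6-methoxyphenyl}-3-hydroxy-3-(4-hydroxyphenyl)propan-1-one (carbinol epimers) | COc1cc(O)c([C@@H]2C[C@H](CCc3ccc(O)cc3)O[C@@H](c3ccc(O)cc3)C2)c(O)c1C(=O)CC(O)c1ccc(O)cc1 | intermediate
23 | (2E)-1-{2,4-dihydroxy-3-[(2R,4R,6S)-2-(4-hydroxyphenyl)-6-[2-(4-hydroxyphenyl)ethyl]oxan-4-yl]-6-methoxyphenyl}-3-(4-hydroxyphenyl)prop-2-en-1-one | COc1cc(O)c([C@@H]2C[C@H](CCc3ccc(O)cc3)O[C@@H](c3ccc(O)cc3)C2)c(O)c1C(=O)/C=C/c1ccc(O)cc1 | target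

## Step count and risks

Total step count: 12. Longest linear sequence: 10 steps (steps 1, 2 and 5 to 12); steps 3 and 4 prepare the aryl iodide.

Steps most likely to fail:

- **Step 5 (Negishi coupling at C4).** Oxidative addition and reductive elimination at the doubly ortho-substituted aryl iodide may be slow, so that β-hydride elimination with chain walking around the ring, or protodezincation, takes over. Fallback: the polarity is reversed. Setting out from bromide 6 and aryllithium 9 (made from 8 as in step 4), 9 is transmetalated with MgBr2·OEt2 to [4-methoxy-2,6-bis(methoxymethoxy)phenyl]magnesium bromide F1. F1 is added slowly to 6 with FeCl3 (5 mol %) and TMEDA in THF at 0 °C, an iron-catalysed Kumada-type coupling that passes through a C4 radical and should again place the aryl group equatorial. The fallback comes back to the route at 12.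

- **Step 10 (decarboxylative arylation at C2).** Oxidative addition of the electron-rich aryl iodide to nickel may be inefficient, the C2 radical may be reduced to the C2–H oxane, or facial selectivity at C2 may erode. Fallback: setting out from acid 17, N-hydroxyphthalimide, DIC and catalytic DMAP in CH2Cl2 should give the redox-active ester 1,3-dioxoisoindolin-2-yl (2S,4R,6S)-4-[3-acetyl-2,6-bis(benzyloxy)-4-methoxyphenyl]-6-{2-[4-(benzyloxy)phenyl]ethyl}oxane-2-carboxylate F2. F2 is coupled with [4-(benzyloxy)phenyl]zinc chloride F3 (from commercial 4-(benzyloxy)phenylmagnesium bromide and ZnCl2) under NiCl2(dme) and dtbbpy in THF/DMF at 25 °C. This thermal decarboxylative Negishi-type arylation uses an aryl nucleophile instead of an aryl halide and light, and the same axial capture of the C2 radical is expected. The fallback comes back to the route at 19.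

- **Step 12 (condensation on the unprotected polyphenol).** The poly-phenoxide enolate may add only slowly to the deactivated phenoxide form of the aldehyde, the chalcone may isomerize to the flavanone, and prolonged strong base may open the oxane at C2 through a quinone methide and epimerize it. Fallback: setting out from 20, allyl bromide and K2CO3 in acetone should give 1-{4-(allyloxy)-3-[(2R,4R,6S)-2-[4-(allyloxy)phenyl]-6-{2-[4-(allyloxy)phenyl]ethyl}oxan-4-yl]-2-hydroxy-6-methoxyphenyl}ethan-1-one F4, in which the hydrogen-bonded hydroxyl stays free. Short Claisen–Schmidt condensation of F4 with commercial 4-(allyloxy)benzaldehyde (KOH, EtOH, 25 °C) should give (2E)-1-{4-(allyloxy)-3-[(2R,4R,6S)-2-[4-(allyloxy)phenyl]-6-{2-[4-(allyloxy)phenyl]ethyl}oxan-4-yl]-2-hydroxy-6-methoxyphenyl}-3-[4-(allyloxy)phenyl]prop-2-en-1-one F5. Neutral deallylation of F5 with Pd(PPh3)4 and morpholine in THF at 25 °C comes back to the route at 23.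

Further compounds
F1 | step 5 | [4-methoxy-2,6-bis(methoxymethoxy)phenyl]magnesium bromide | Br[Mg]c1c(OCOC)cc(OC)cc1OCOC
F2 | step 10 | 1,3-dioxoisoindolin-2-yl (2S,4R,6S)-4-[3-acetyl-2,6-bis(benzyloxy)-4-methoxyphenyl]-6-{2-[4-(benzyloxy)phenyl]ethyl}oxane-2-carboxylate | COc1cc(OCc2ccccc2)c([C@@H]2C[C@H](CCc3ccc(OCc4ccccc4)cc3)O[C@H](C(=O)ON3C(=O)c4ccccc4C3=O)C2)c(OCc2ccccc2)c1C(C)=O
F3 | step 10 | [4-(benzyloxy)phenyl]zinc chloride | Cl[Zn]c1ccc(OCc2ccccc2)cc1
F4 | step 12 | 1-{4-(allyloxy)-3-[(2R,4R,6S)-2-[4-(allyloxy)phenyl]-6-{2-[4-(allyloxy)phenyl]ethyl}oxan-4-yl]-2-hydroxy-6-methoxyphenyl}ethan-1-one | COc1cc(OCC=C)c([C@@H]2C[C@H](CCc3ccc(OCC=C)cc3)O[C@@H](c3ccc(OCC=C)cc3)C2)c(O)c1C(C)=O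
F5 | step 12 | (2E)-1-{4-(allyloxy)-3-[(2R,4R,6S)-2-[4-(allyloxy)phenyl]-6-{2-[4-(allyloxy)phenyl]ethyl}oxan-4-yl]-2-hydroxy-6-methoxyphenyl}-3-[4-(allyloxy)phenyl]prop-2-en-1-one | COc1cc(OCC=C)c([C@@H]2C[C@H](CCc3ccc(OCC=C)cc3)O[C@@H](c3ccc(OCC=C)cc3)C2)c(O)c1C(=O)/C=C/c1ccc(OCC=C)cc1
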